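**Retrosynthetic overview**
1. The cyclobutane is cut by retro-[2+2] into two molecules of the (E)-pyranonyl-butenoic acid 8. Forward, this is a last-step head-to-head photodimerisation of the unprotected acid in its crystalline 2:1 ethylenediammonium salt, which sets all four stereocentres at once.
2. Acid 8 comes from ethyl ester 7, and 7 from 4-hydroxy-2-pyranone 6 by O-methylation.
3. The pyranone ring of 6 comes from lactonisation of the triketide-type 3,5-diketo ester 5, as in polyketide pyranone biosynthesis.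
4. Diketo ester 5 comes from aldol 4, made from the dianion of ethyl 2-methylacetoacetate 1 and the C5 aldehyde ester 2.
5. Ring order: pyranone first (step 2), cyclobutane last (step 5).

Assumption: the target as drawn has an internal mirror plane (meso, (1R,2S,3R,4S): pyranones cis to each other, CO2H groups cis to each other, each pyranone trans to the neighbouring CO2H), so only this relative configuration has to be set and no absolute stereocontrol is needed.

**Route**

Step 1
Reactants: 1 ethyl 2-methyl-3-oxobutanoate (ethyl 2-methylacetoacetate, racemic); 2 ethyl (E)-3-methyl-4-oxobut-2-enoate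
Product: 4 diethyl (E)-4-hydroxy-3,7-dimethyl-6-oxooct-2-enedioate (mixture of diastereomers), via sodium lithium dienolate 3 (not isolated)
Conditions: NaH (1.1 equiv), THF, 0 °C; n-BuLi (1.05 equiv), 0 °C; 2 (0.9 equiv), −78 °C; AcOH, −78 °C
Reagents that add atoms: none
Why: Dianion (Weiler) aldol addition: the hard γ-carbanion of the β-keto ester dianion adds 1,2 to the aldehyde of 2 at −78 °C faster than to its ester or enoate carbon, and the two new stereocentres (C4, C7) need no control because both are erased in step 2.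

Step 2
Reactants: 4 diethyl (E)-4-hydroxy-3,7-dimethyl-6-oxooct-2-enedioate
Product: 6 ethyl (E)-3-(4-hydroxy-3-methyl-2-oxo-2H-pyran-6-yl)but-2-enoate, via diketo ester 5 (not isolated)
Conditions: IBX (3 equiv), EtOAc, 77 °C; filter; DBU (2 equiv), 20 → 50 °C; 1 M HCl
Reagents that add atoms: none
Why: IBX oxidation of the β-hydroxy ketone to the 1,3-diketone is followed by DBU-promoted enol-lactonisation (the enol oxygen of the ketone next to the alkene attacks the β-keto ester carbonyl with loss of ethanol), the polyketide-type triketide-to-pyranone ring closure; the product is achiral and the E-enoate is the thermodynamic isomer.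

Step 3
Reactants: 6 ethyl (E)-3-(4-hydroxy-3-methyl-2-oxo-2H-pyran-6-yl)but-2-enoate
Product: 7 ethyl (E)-3-(4-methoxy-3-methyl-2-oxo-2H-pyran-6-yl)but-2-enoate
Conditions: Me2SO4 (1.5 equiv), K2CO3 (2 equiv), acetone, 20 → 56 °C
Reagents that add atoms: dimethyl sulfate, COS(=O)(=O)OC
Why: SN2 O-methylation (Williamson type) of the potassium salt of the vinylogous acid: K2CO3/Me2SO4 in acetone favours the 4-methoxy-2-pyranone over the 2-methoxy-4-pyranone, and C-3 is blocked against C-alkylation by its methyl group; no stereocentre.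

Step 4
Reactants: 7 ethyl (E)-3-(4-methoxy-3-methyl-2-oxo-2H-pyran-6-yl)but-2-enoate
Product: 8 (E)-3-(4-methoxy-3-methyl-2-oxo-2H-pyran-6-yl)but-2-enoic acid
Conditions: Me3SnOH (5 equiv), 1,2-dichloroethane, 80 °C, dark; 1 M HCl
Reagents that add atoms: trimethyltin hydroxide, C[Sn](C)(C)O
Why: Trimethyltin hydroxide ester cleavage runs under neutral conditions through the stannyl ester, so the hydroxide-sensitive 2-pyranone lactone and its vinylogous methyl ester survive; no stereocentre is involved and the E geometry is kept by excluding light.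

Step 5
Reactants: 8 (E)-3-(4-methoxy-3-methyl-2-oxo-2H-pyran-6-yl)but-2-enoic acid (two molecules)
Product: 11 (1R,2S,3R,4S)-3,4-bis(4-methoxy-3-methyl-2-oxo-2H-pyran-6-yl)-3,4-dimethylcyclobutane-1,2-dicarboxylic acid (meso; the target), via ethylenediammonium monomer salt 9 (not isolated), via ethylenediammonium dimer salt 10 (not isolated)
Conditions: ethylenediamine (0.5 equiv), MeOH, 20 °C, evaporate to a crystalline film; hν (365 nm), solid state, 20 °C, N2; 1 M HCl
Reagents that add atoms: none
Why: Topochemical [2+2] photodimerisation (Schmidt's distance rule) inside the 2:1 ethylenediammonium double salt, a known way to steer cinnamate-type acids to β-truxinic-type dimers: the diammonium bridge stacks two carboxylates parallel and head-to-head within about 4 Å, so suprafacial addition with retention of both E geometries gives only the syn head-to-head cyclobutane (pyranones cis to each other, CO2H groups cis to each other, pyranone trans to the neighbouring CO2H), i.e. the meso (1R,2S,3R,4S) isomer, while 365 nm light excites only the conjugated monomer and not the product pyranones.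

**Compound list**
1 | ethyl 2-methyl-3-oxobutanoate (racemic) | CCOC(=O)C(C)C(C)=O | starting material
2 | ethyl (E)-3-methyl-4-oxobut-2-enoate | CCOC(=O)/C=C(\C)C=O | starting material
3 | sodium lithium dienolate (dianion) of 1, not isolated | [Na+].[Li+].C=C([O-])C(C)=C([O-])OCC | intermediate
4 | diethyl (E)-4-hydroxy-3,7-dimethyl-6-oxooct-2-enedioate (diastereomer mixture) | CCOC(=O)C(C)C(=O)CC(O)/C(C)=C/C(=O)OCC | intermediate
5 | diethyl (E)-3,7-dimethyl-4,6-dioxooct-2-enedioate, not isolated | CCOC(=O)C(C)C(=O)CC(=O)/C(C)=C/C(=O)OCC | intermediate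
6 | ethyl (E)-3-(4-hydroxy-3-methyl-2-oxo-2H-pyran-6-yl)but-2-enoate | CCOC(=O)/C=C(\C)c1cc(O)c(C)c(=O)o1 | intermediate
7 | ethyl (E)-3-(4-methoxy-3-methyl-2-oxo-2H-pyran-6-yl)but-2-enoate | CCOC(=O)/C=C(\C)c1cc(OC)c(C)c(=O)o1 | intermediate
8 | (E)-3-(4-methoxy-3-methyl-2-oxo-2H-pyran-6-yl)but-2-enoic acid | COc1cc(/C(C)=C/C(=O)O)oc(=O)c1C | intermediate
9 | ethylenediammonium bis[(E)-3-(4-methoxy-3-methyl-2-oxo-2H-pyran-6-yl)but-2-enoate], not isolated | COc1cc(/C(C)=C/C(=O)[O-])oc(=O)c1C.COc1cc(/C(C)=C/C(=O)[O-])oc(=O)c1C.[NH3+]CC[NH3+] | intermediate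
10 | ethylenediammonium (1R,2S,3R,4S)-3,4-bis(4-methoxy-3-methyl-2-oxo-2H-pyran-6-yl)-3,4-dimethylcyclobutane-1,2-dicarboxylate, not isolated | COc1cc([C@@]2(C)[C@H](C(=O)[O-])[C@H](C(=O)[O-])[C@@]2(C)c2cc(OC)c(C)c(=O)o2)oc(=O)c1C.[NH3+]CC[NH3+] | intermediate
11 | (1R,2S,3R,4S)-3,4-bis(4-methoxy-3-methyl-2-oxo-2H-pyran-6-yl)-3,4-dimethylcyclobutane-1,2-dicarboxylic acid (meso) | COc1cc([C@@]2(C)[C@H](C(=O)O)[C@H](C(=O)O)[C@@]2(C)c2cc(OC)c(C)c(=O)o2)oc(=O)c1C | target

**Totals**
Total step count: 5. Longest linear sequence: 5 steps (1/2 → 4 → 6 → 7 → 8 → 11).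

**Steps most likely to fail, with fallbacks**

Step 5 is the riskiest. The salt 9 may crystallise in a photostable or head-to-tail packing, the β-methyl group may keep the alkenes too far apart, or the pyranone C5=C6 bond may react instead. The fallback replaces the non-covalent template by a covalent one. It sets out from 8 and comes back at 11. Two molecules of 8 are esterified onto naphthalene-1,8-diol (0.5 equiv, EDC·HCl, DMAP, CH2Cl2) to give naphthalene-1,8-diyl bis[(E)-3-(4-methoxy-3-methyl-2-oxo-2H-pyran-6-yl)but-2-enoate] F1. The peri-diester holds both enoates stacked head-to-head, so 365 nm irradiation (solid film or dilute CH2Cl2) closes the ring intramolecularly to naphthalene-1,8-diyl (1R,2S,3R,4S)-3,4-bis(4-methoxy-3-methyl-2-oxo-2H-pyran-6-yl)-3,4-dimethylcyclobutane-1,2-dicarboxylate F2. Brief LiOH treatment (THF/H2O, 0 °C) cleaves the two labile aryl esters and releases 11 together with the diol.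

Step 2 is the second risk. Under DBU the diketo ester 5 carries a doubly activated alkene that can undergo Michael addition or oligomerise before it lactonises. The fallback closes the ring without base through an acylketene. It sets out from 2 and comes back at 6. The dianion aldol of step 1 is run on tert-butyl 2-methyl-3-oxobutanoate in place of 1 to give 8-tert-butyl 1-ethyl (E)-4-hydroxy-3,7-dimethyl-6-oxooct-2-enedioate F3. IBX oxidation gives, this time isolated, 8-tert-butyl 1-ethyl (E)-3,7-dimethyl-4,6-dioxooct-2-enedioate F4. Heating F4 in toluene or xylene (110–140 °C) expels tert-butanol, and the acylketene formed is trapped by the enol oxygen to give 6.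

Step 4 is the third risk. The conjugated, β,β-disubstituted ethyl ester may react sluggishly with Me3SnOH, and hydroxide alternatives may open the pyranone or cleave its 4-methoxy group. The fallback avoids ester hydrolysis by carrying the side-chain terminus as an aldehyde acetal and unveiling the acid by oxidation. It sets out from 1 and comes back at 8.
- The dianion 3 from 1 is added to (E)-4,4-dimethoxy-2-methylbut-2-enal (COC(OC)/C=C(\C)C=O; assumed purchasable) to give ethyl (E)-5-hydroxy-8,8-dimethoxy-2,6-dimethyl-3-oxooct-6-enoate F5.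
- IBX gives ethyl (E)-8,8-dimethoxy-2,6-dimethyl-3,5-dioxooct-6-enoate F6, which DBU lactonises to 6-[(E)-4,4-dimethoxybut-2-en-2-yl]-4-hydroxy-3-methyl-2H-pyran-2-one F7.
- Me2SO4/K2CO3 gives 6-[(E)-4,4-dimethoxybut-2-en-2-yl]-4-methoxy-3-methyl-2H-pyran-2-one F8.
- TsOH in acetone/H2O unmasks (E)-3-(4-methoxy-3-methyl-2-oxo-2H-pyran-6-yl)but-2-enal F9.
- Pinnick oxidation (NaClO2, NaH2PO4, 2-methyl-2-butene, t-BuOH/H2O) gives 8.

This variant also removes the Michael acceptor from the lactonisation.

**Further compounds**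
F1 | step 5 | naphthalene-1,8-diyl bis[(E)-3-(4-methoxy-3-methyl-2-oxo-2H-pyran-6-yl)but-2-enoate] | COc1cc(/C(C)=C/C(=O)Oc2cccc3cccc(OC(=O)/C=C(\C)c4cc(OC)c(C)c(=O)o4)c23)oc(=O)c1C
F2 | step 5 | naphthalene-1,8-diyl (1R,2S,3R,4S)-3,4-bis(4-methoxy-3-methyl-2-oxo-2H-pyran-6-yl)-3,4-dimethylcyclobutane-1,2-dicarboxylate | COc1cc([C@@]2(C)[C@H](C(=O)Oc3cccc4cccc(OC5=O)c34)[C@H]5[C@@]2(C)c2cc(OC)c(C)c(=O)o2)oc(=O)c1C
F3 | step 2 | 8-tert-butyl 1-ethyl (E)-4-hydroxy-3,7-dimethyl-6-oxooct-2-enedioate | CC(C)(C)OC(=O)C(C)C(=O)CC(O)/C(C)=C/C(=O)OCC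
F4 | step 2 | 8-tert-butyl 1-ethyl (E)-3,7-dimethyl-4,6-dioxooct-2-enedioate | CC(C)(C)OC(=O)C(C)C(=O)CC(=O)/C(C)=C/C(=O)OCC
F5 | step 4 | ethyl (E)-5-hydroxy-8,8-dimethoxy-2,6-dimethyl-3-oxooct-6-enoate | CCOC(=O)C(C)C(=O)CC(O)/C(C)=C/C(OC)OC
F6 | step 4 | ethyl (E)-8,8-dimethoxy-2,6-dimethyl-3,5-dioxooct-6-enoate | CCOC(=O)C(C)C(=O)CC(=O)/C(C)=C/C(OC)OC
F7 | step 4 | 6-[(E)-4,4-dimethoxybut-2-en-2-yl]-4-hydroxy-3-methyl-2H-pyran-2-one | COC(OC)/C=C(\C)c1cc(O)c(C)c(=O)o1
F8 | step 4 | 6-[(E)-4,4-dimethoxybut-2-en-2-yl]-4-methoxy-3-methyl-2H-pyran-2-one | COC(OC)/C=C(\C)c1cc(OC)c(C)c(=O)o1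
F9 | step 4 | (E)-3-(4-methoxy-3-methyl-2-oxo-2H-pyran-6-yl)but-2-enal | O=C/C=C(\C)c1cc(OC)c(C)c(=O)o1
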